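## Retrosynthetic overview

1. Isogmelinol 23 ⇐ closure of ring A (O7–C8) in triol 21 ⇐ LiAlH4 opening of the 1-hydroxy furofuranone 20.
2. 20 ⇐ ring B by intramolecular opening of spiro-epoxy lactone 19 at the benzylic carbon C2 (sets 1-OH and C2) ⇐ (E)-α-veratrylidene lactone 17.
3. 17 ⇐ intermolecular aldol of the enolate of γ-lactone 13 with veratraldehyde (C1–C2 bond), then dehydration.
4. 13 ⇐ key intermolecular Evans syn-aldol of N-pentenoyl oxazolidinone 4 with veratraldehyde (C5–C6 bond, sets C5 and C6), then auxiliary removal, alkene cleavage and lactol oxidation.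
5. Ring order: γ-lactone (carries the atoms of ring A) → ring B (tetrahydrofuran) → ring A re-closed as the cyclic ether.

Assumption: the SMILES is read as (1S,2R,5R,6S)-2,6-bis(3,4-dimethoxyphenyl)-3,7-dioxabicyclo[3.3.0]octan-1-ol with both aryl groups exo (cis to 1-OH and 5-H); this numbering is used throughout (ring A = C5, C6, O7, C8, C1; ring B = C1, C2, O3, C4, C5), and DMDO is taken as a freshly prepared acetone solution.

Abbreviations: Ar = 3,4-dimethoxyphenyl; TBS = tert-butyldimethylsilyl.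

## Route

Step 1
Reactants: 1 (S)-4-benzyloxazolidin-2-one; 2 pent-4-enoyl chloride
Product: 4 (S)-4-benzyl-3-(pent-4-enoyl)oxazolidin-2-one, via N-lithio oxazolidinone 3 (not isolated)
Conditions: n-BuLi, THF, −78 °C; then 2, −78 to 0 °C
Reagents that add atoms: none
Why: N-acylation (nucleophilic acyl substitution) of the lithiated oxazolidinone by the acid chloride is a standard high-yielding reaction that creates no stereocenter and leaves the auxiliary center untouched.

Step 2
Reactants: 4 (S)-4-benzyl-3-(pent-4-enoyl)oxazolidin-2-one; 5 3,4-dimethoxybenzaldehyde (veratraldehyde)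
Product: 7 (S)-4-benzyl-3-[(2S)-2-[(S)-Ar(hydroxy)methyl]pent-4-enoyl]oxazolidin-2-one, via boron enolate 6 (not isolated)
Conditions: n-Bu2BOTf, i-Pr2NEt, CH2Cl2, −78 to 0 °C; then 5, −78 to 0 °C; then pH 7 buffer, MeOH, 30% H2O2, 0 °C
Reagents that add atoms: none
Why: Evans syn-aldol reaction: the Z-boron enolate adds to the aldehyde through a Zimmerman–Traxler chair on the enolate face away from the benzyl group, which joins the two fragments at C5–C6 and sets C5 and C6 (the 2S,1'S syn adduct) in one step.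

Step 3
Reactants: 7 Evans syn-aldol adduct
Product: 8 (1S,2R)-2-allyl-1-Ar-propane-1,3-diol
Conditions: LiBH4, H2O (1 equiv), Et2O/THF, 0 °C
Reagents that add atoms: none
Why: Hydride reduction of the activated imide carbonyl (reductive cleavage of the auxiliary) at 0 °C gives the 1,3-diol without retro-aldol and without touching either stereocenter, and the auxiliary is recovered.

Step 4
Reactants: 8 (1S,2R)-2-allyl-1-Ar-propane-1,3-diol
Product: 9 (1S,2R)-2-[(TBS-oxy)methyl]-1-Ar-pent-4-en-1-ol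
Conditions: TBSCl (1.05 equiv), imidazole, CH2Cl2, 0 °C
Reagents that add atoms: tert-butyldimethylsilyl chloride, CC(C)(C)[Si](C)(C)Cl
Why: Selective silylation of the unhindered primary hydroxyl over the secondary benzylic one with one equivalent of TBSCl leaves the benzylic OH free for lactol formation.

Step 5
Reactants: 9 (1S,2R)-2-[(TBS-oxy)methyl]-1-Ar-pent-4-en-1-ol
Product: 12 (4R,5S)-4-[(TBS-oxy)methyl]-5-Ar-tetrahydrofuran-2-ol (lactol; both anomers), via vicinal diol 10 (not isolated), via hydroxy aldehyde 11 (not isolated)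
Conditions: OsO4 (2 mol%), NaIO4 (4 equiv), 2,6-lutidine, dioxane/H2O 3:1, rt
Reagents that add atoms: OsO4, O=[Os](=O)(=O)=O (oxygen carrier); NaIO4, [Na+].[O-]I(=O)(=O)=O (restores OsO4)
Why: Lemieux–Johnson oxidative cleavage (OsO4 dihydroxylation then NaIO4 glycol cleavage) removes the terminal carbon, and the γ-hydroxy aldehyde closes spontaneously to the five-membered lactol while 2,6-lutidine buffers the mixture; no stereocenter of the chain is touched.

Step 6
Reactants: 12 lactol
Product: 13 (4R,5S)-4-[(TBS-oxy)methyl]-5-Ar-dihydrofuran-2(3H)-one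
Conditions: (n-Pr4N)RuO4 (5 mol%), NMO, 4 Å MS, CH2Cl2, rt
Reagents that add atoms: none
Why: Ley–Griffith oxidation converts the lactol to the γ-lactone under neutral conditions that spare the silyl ether and the electron-rich arene, giving the trans-4,5-disubstituted lactone whose trans relationship follows from the syn aldol.

Step 7
Reactants: 13 trans γ-lactone; 5 3,4-dimethoxybenzaldehyde (veratraldehyde)
Product: 15 (3R,4R,5S)-4-[(TBS-oxy)methyl]-5-Ar-3-[Ar(hydroxy)methyl]dihydrofuran-2(3H)-one (both carbinol epimers), via lithium enolate 14 (not isolated)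
Conditions: LiN(i-Pr)2, THF, −78 °C; then 5, −78 °C; aq. NH4Cl
Reagents that add atoms: none
Why: Intermolecular aldol addition of the lactone lithium enolate to veratraldehyde forms the C1–C2 bond anti to the C4 substituent on the ring, and the mixed carbinol configuration does not matter because both new centers are erased in step 8.

Step 8
Reactants: 15 β-hydroxy lactone (both carbinol epimers)
Product: 17 (3E,4R,5S)-4-[(TBS-oxy)methyl]-3-(3,4-dimethoxybenzylidene)-5-Ar-dihydrofuran-2(3H)-one, via benzylic mesylate 16 (not isolated)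
Conditions: MsCl, Et3N, CH2Cl2, 0 °C; then DBU, 0 °C to rt
Reagents that add atoms: none
Why: Mesylation followed by base-induced E1cB elimination (aldol condensation completed) gives the conjugated alkylidene lactone as the thermodynamically preferred E isomer with the aryl group anti to the lactone carbonyl.

Step 9
Reactants: 17 (E)-α-veratrylidene lactone
Product: 18 (2S,3R,6S,7R)-7-[(TBS-oxy)methyl]-2,6-bis-Ar-1,5-dioxaspiro[2.4]heptan-4-one
Conditions: DMDO (acetone solution, 3 equiv), CH2Cl2, 0 °C to rt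
Reagents that add atoms: dimethyldioxirane (DMDO), CC1(C)OO1
Why: Concerted, stereospecific dioxirane epoxidation occurs on the alkene face anti to the neighbouring CH2OTBS group (held pseudoaxial by allylic 1,3-strain with the aryl group), which fixes the future C1 oxygen cis to H5 and the E geometry fixes C2 as S, under neutral conditions that the acid-labile aryl epoxide survives.

Step 10
Reactants: 18 spiro-epoxy lactone
Product: 20 (1R,2R,5R,6S)-1-hydroxy-2,6-bis-Ar-3,7-dioxabicyclo[3.3.0]octan-8-one, via hydroxy epoxide 19 (not isolated)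
Conditions: Bu4NF/AcOH (1:1), THF, 0 °C to rt; then CSA (10 mol%), CH2Cl2, 0 °C
Reagents that add atoms: none
Why: Buffered fluoride desilylation followed by acid-catalysed intramolecular epoxide opening (5-endo mode, favoured at the veratryl-stabilised benzylic carbon) closes ring B with inversion at C2 to the exo-aryl 2R center, the epoxide oxygen becoming the tertiary 1-OH, and only the cis-fused bicycle can form.

Step 11
Reactants: 20 1-hydroxy furofuranone
Product: 21 (2R,3S,4R)-2-Ar-4-[(S)-Ar(hydroxy)methyl]-3-(hydroxymethyl)tetrahydrofuran-3-ol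
Conditions: LiAlH4, THF, 0 °C to rt; H2O/aq. NaOH work-up
Reagents that add atoms: none
Why: LiAlH4 reduction of the lactone cleaves only the acyl C8–O7 bond to give the primary alcohol and the benzylic alcohol, so C6 and all other stereocenters are retained.

Step 12
Reactants: 21 triol
Product: 23 isogmelinol (1S,2R,5R,6S)-2,6-bis-Ar-3,7-dioxabicyclo[3.3.0]octan-1-ol, via primary mesylate 22 (not isolated)
Conditions: MsCl (1.1 equiv), pyridine, CH2Cl2, 0 °C to rt
Reagents that add atoms: none
Why: Chemoselective mesylation of the primary hydroxyl in pyridine (the tertiary and the hindered benzylic hydroxyls react far more slowly) is followed by intramolecular Williamson-type 5-exo-tet etherification by the C6 hydroxyl, which closes ring A with retention at C6 and gives isogmelinol.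

## Compound list

1 | (S)-4-benzyloxazolidin-2-one | O=C1OC[C@H](Cc2ccccc2)N1 | starting material
2 | pent-4-enoyl chloride | C=CCCC(=O)Cl | starting material
3 | lithium (S)-4-benzyl-2-oxooxazolidin-3-ide (N-lithio oxazolidinone; not isolated) | [Li]N1[C@@H](Cc2ccccc2)COC1=O | intermediate
4 | (S)-4-benzyl-3-(pent-4-enoyl)oxazolidin-2-one | C=CCCC(=O)N1[C@@H](Cc2ccccc2)COC1=O | intermediate
5 | 3,4-dimethoxybenzaldehyde (veratraldehyde) | COc1ccc(C=O)cc1OC | starting material
6 | (Z)-dibutylboron enolate of 4 (not isolated) | C=CC/C=C(\OB(CCCC)CCCC)N1[C@@H](Cc2ccccc2)COC1=O | intermediate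
7 | (S)-4-benzyl-3-[(2S)-2-[(S)-(3,4-dimethoxyphenyl)(hydroxy)methyl]pent-4-enoyl]oxazolidin-2-one | C=CC[C@@H]([C@H](O)c1ccc(OC)c(OC)c1)C(=O)N1[C@@H](Cc2ccccc2)COC1=O | intermediate
8 | (1S,2R)-2-allyl-1-(3,4-dimethoxyphenyl)propane-1,3-diol | C=CC[C@@H]([C@H](O)c1ccc(OC)c(OC)c1)CO | intermediate
9 | (1S,2R)-2-{[(tert-butyldimethylsilyl)oxy]methyl}-1-(3,4-dimethoxyphenyl)pent-4-en-1-ol | C=CC[C@@H]([C@H](O)c1ccc(OC)c(OC)c1)CO[Si](C)(C)C(C)(C)C | intermediate
10 | (1S,2R)-2-{[(tert-butyldimethylsilyl)oxy]methyl}-1-(3,4-dimethoxyphenyl)pentane-1,4,5-triol (C4 epimers; not isolated) | OCC(O)C[C@@H]([C@H](O)c1ccc(OC)c(OC)c1)CO[Si](C)(C)C(C)(C)C | intermediate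
11 | (3R,4S)-3-{[(tert-butyldimethylsilyl)oxy]methyl}-4-(3,4-dimethoxyphenyl)-4-hydroxybutanal (not isolated) | O=CC[C@@H]([C@H](O)c1ccc(OC)c(OC)c1)CO[Si](C)(C)C(C)(C)C | intermediate
12 | (4R,5S)-4-{[(tert-butyldimethylsilyl)oxy]methyl}-5-(3,4-dimethoxyphenyl)tetrahydrofuran-2-ol (both anomers) | OC1C[C@H](CO[Si](C)(C)C(C)(C)C)[C@@H](c2ccc(OC)c(OC)c2)O1 | intermediate
13 | (4R,5S)-4-{[(tert-butyldimethylsilyl)oxy]methyl}-5-(3,4-dimethoxyphenyl)dihydrofuran-2(3H)-one | O=C1C[C@H](CO[Si](C)(C)C(C)(C)C)[C@@H](c2ccc(OC)c(OC)c2)O1 | intermediate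
14 | lithium (4R,5S)-4-{[(tert-butyldimethylsilyl)oxy]methyl}-5-(3,4-dimethoxyphenyl)-4,5-dihydrofuran-2-olate (not isolated) | [Li]OC1=C[C@H](CO[Si](C)(C)C(C)(C)C)[C@@H](c2ccc(OC)c(OC)c2)O1 | intermediate
15 | (3R,4R,5S)-4-{[(tert-butyldimethylsilyl)oxy]methyl}-5-(3,4-dimethoxyphenyl)-3-[(3,4-dimethoxyphenyl)(hydroxy)methyl]dihydrofuran-2(3H)-one (both carbinol epimers) | O=C1[C@@H](C(O)c2ccc(OC)c(OC)c2)[C@H](CO[Si](C)(C)C(C)(C)C)[C@@H](c3ccc(OC)c(OC)c3)O1 | intermediate
16 | methanesulfonate of 15 at the benzylic carbinol (both epimers; not isolated) | O=C1[C@@H](C(OS(C)(=O)=O)c2ccc(OC)c(OC)c2)[C@H](CO[Si](C)(C)C(C)(C)C)[C@@H](c3ccc(OC)c(OC)c3)O1 | intermediate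
17 | (3E,4R,5S)-4-{[(tert-butyldimethylsilyl)oxy]methyl}-3-(3,4-dimethoxybenzylidene)-5-(3,4-dimethoxyphenyl)dihydrofuran-2(3H)-one | O=C1/C(=C/c2ccc(OC)c(OC)c2)[C@H](CO[Si](C)(C)C(C)(C)C)[C@@H](c3ccc(OC)c(OC)c3)O1 | intermediate
18 | (2S,3R,6S,7R)-7-{[(tert-butyldimethylsilyl)oxy]methyl}-2,6-bis(3,4-dimethoxyphenyl)-1,5-dioxaspiro[2.4]heptan-4-one | O=C1[C@@]2(O[C@H]2c3ccc(OC)c(OC)c3)[C@H](CO[Si](C)(C)C(C)(C)C)[C@@H](c4ccc(OC)c(OC)c4)O1 | intermediate
19 | (2S,3R,6S,7R)-2,6-bis(3,4-dimethoxyphenyl)-7-(hydroxymethyl)-1,5-dioxaspiro[2.4]heptan-4-one (not isolated) | O=C1[C@@]2(O[C@H]2c3ccc(OC)c(OC)c3)[C@H](CO)[C@@H](c4ccc(OC)c(OC)c4)O1 | intermediate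
20 | (1R,2R,5R,6S)-1-hydroxy-2,6-bis(3,4-dimethoxyphenyl)-3,7-dioxabicyclo[3.3.0]octan-8-one (target numbering; lactone carbonyl at C8) | COc1ccc([C@H]2OC(=O)[C@]3(O)[C@@H](c4ccc(OC)c(OC)c4)OC[C@H]23)cc1OC | intermediate
21 | (2R,3S,4R)-2-(3,4-dimethoxyphenyl)-4-[(S)-(3,4-dimethoxyphenyl)(hydroxy)methyl]-3-(hydroxymethyl)tetrahydrofuran-3-ol | COc1ccc([C@@H](O)[C@H]2CO[C@H](c3ccc(OC)c(OC)c3)[C@@]2(O)CO)cc1OC | intermediate
22 | {(2R,3S,4R)-2-(3,4-dimethoxyphenyl)-4-[(S)-(3,4-dimethoxyphenyl)(hydroxy)methyl]-3-hydroxytetrahydrofuran-3-yl}methyl methanesulfonate (not isolated) | COc1ccc([C@@H](O)[C@H]2CO[C@H](c3ccc(OC)c(OC)c3)[C@@]2(O)COS(C)(=O)=O)cc1OC | intermediate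
23 | isogmelinol, (1S,2R,5R,6S)-2,6-bis(3,4-dimethoxyphenyl)-3,7-dioxabicyclo[3.3.0]octan-1-ol | COc1ccc([C@H]2OC[C@]3(O)[C@@H](c4ccc(OC)c(OC)c4)OC[C@H]23)cc1OC | target

## Summary and risks

Total step count: 12. Longest linear sequence: 12 steps (from 1 or 2 to 23; veratraldehyde 5 enters twice).

Steps most likely to fail:

Step 9 (epoxidation of a hindered, electron-poor trisubstituted alkene; rate and face selectivity). The fallback sets out from 17 and comes back to the route at 20. Catalytic OsO4 with NMO in acetone/H2O dihydroxylates the same open face and gives the diol lactone F1. Bu4NF/AcOH then frees the primary alcohol to give the triol lactone F2. BF3·OEt2 in CH2Cl2 at −20 to 0 °C ionises the veratryl carbinol, and the C4 hydroxyl captures the cation to give 20 with the exo aryl group. C1 is then set by the dihydroxylation face and C2 by cation capture under product-stability control, not by stereospecific epoxide inversion.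

Step 10 (cyclisation of the epoxy alcohol; possible lactone migration under fluoride or acyl-shift rearrangement of the aryl epoxide under acid). The fallback sets out from 15 and comes back to the route at 20, avoiding the alkylidene lactone and the epoxide altogether. Et3SiOTf and 2,6-lutidine protect the aldol hydroxyl to give the bis-silyl ether F3. KN(SiMe3)2 in THF at −78 °C followed by 2-(benzenesulfonyl)-3-phenyloxaziridine hydroxylates the enolate anti to the CH2OTBS group and gives the α-hydroxy lactone F4, in which the carbinol side chain is now cis to C4. Bu4NF/AcOH removes both silyl groups to give the triol lactone F5 as both carbinol epimers. BF3·OEt2 in CH2Cl2 then converts both epimers through the same benzylic cation into 20.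

Step 12 (mono-mesylation of a neopentyl-type primary hydroxyl next to a benzylic and a tertiary hydroxyl, then displacement at a neopentyl carbon). The fallback sets out from 21 and comes back to the route at 23 and makes no new compound (F0). Catalytic CSA in CH2Cl2 (or dilute HCl in EtOH) ionises the C6 veratryl carbinol and the C8 hydroxyl captures the cation, so the ring A bond is made at the benzylic carbon and not at the primary carbon. Reversible ionisation of both benzylic ethers funnels the material to the exo,exo isomer, which is the acid-stable member of this family.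

Further compounds

F1 | step 9 | (3R,4R,5S)-4-{[(tert-butyldimethylsilyl)oxy]methyl}-5-(3,4-dimethoxyphenyl)-3-[(S)-(3,4-dimethoxyphenyl)(hydroxy)methyl]-3-hydroxydihydrofuran-2(3H)-one (diol lactone) | O=C1[C@](O)([C@@H](O)c2ccc(OC)c(OC)c2)[C@H](CO[Si](C)(C)C(C)(C)C)[C@@H](c3ccc(OC)c(OC)c3)O1
F2 | step 9 | (3R,4R,5S)-5-(3,4-dimethoxyphenyl)-3-[(S)-(3,4-dimethoxyphenyl)(hydroxy)methyl]-3-hydroxy-4-(hydroxymethyl)dihydrofuran-2(3H)-one (triol lactone) | O=C1[C@](O)([C@@H](O)c2ccc(OC)c(OC)c2)[C@H](CO)[C@@H](c3ccc(OC)c(OC)c3)O1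
F3 | step 10 | (3R,4R,5S)-4-{[(tert-butyldimethylsilyl)oxy]methyl}-5-(3,4-dimethoxyphenyl)-3-{(3,4-dimethoxyphenyl)[(triethylsilyl)oxy]methyl}dihydrofuran-2(3H)-one (bis-silyl ether; both carbinol epimers) | O=C1[C@@H](C(O[Si](CC)(CC)CC)c2ccc(OC)c(OC)c2)[C@H](CO[Si](C)(C)C(C)(C)C)[C@@H](c3ccc(OC)c(OC)c3)O1
F4 | step 10 | (3R,4R,5S)-4-{[(tert-butyldimethylsilyl)oxy]methyl}-5-(3,4-dimethoxyphenyl)-3-{(3,4-dimethoxyphenyl)[(triethylsilyl)oxy]methyl}-3-hydroxydihydrofuran-2(3H)-one (α-hydroxy lactone; both carbinol epimers) | O=C1[C@](O)(C(O[Si](CC)(CC)CC)c2ccc(OC)c(OC)c2)[C@H](CO[Si](C)(C)C(C)(C)C)[C@@H](c3ccc(OC)c(OC)c3)O1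
F5 | step 10 | (3R,4R,5S)-5-(3,4-dimethoxyphenyl)-3-[(3,4-dimethoxyphenyl)(hydroxy)methyl]-3-hydroxy-4-(hydroxymethyl)dihydrofuran-2(3H)-one (triol lactone; both carbinol epimers) | O=C1[C@](O)(C(O)c2ccc(OC)c(OC)c2)[C@H](CO)[C@@H](c3ccc(OC)c(OC)c3)O1
F0 | step 12 | none | none
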